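**Assumption:** the target has no stereocentre and is achiral, so there is no enantiomer to select; the route makes the compound exactly as drawn.

## Retrosynthetic overview

1. The only ring, the 25-membered lactone, is closed last by macrolactonisation of 24-hydroxytetracosanoic acid.
2. The C10 methylene comes from a ketone (Wolff–Kishner), and the ketone from a tert-butyl β-keto ester (acidolysis and decarboxylation).
3. The key C10–C11 bond is made by a crossed Claisen condensation: lithium enolate of tert-butyl 15-(benzyloxy)pentadecanoate plus methyl 10-chloro-10-oxodecanoate.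
4. The C15 fragment comes from ω-pentadecalactone (its carboxyl carbon is later lost as CO2) and the C10 fragment from monomethyl sebacate: 14 + 10 = 24 carbons.

## Route

Step 1
Reactants: 1 ω-pentadecalactone
Product: 3 15-hydroxypentadecanoic acid, via potassium 15-hydroxypentadecanoate 2 (not isolated)
Conditions: KOH (2 equiv), MeOH/H2O 4:1, reflux; then 2 M HCl to pH 2
Reagents that add atoms: potassium hydroxide, [K+].[OH-]
Why: Saponification of the lactone is driven to completion by carboxylate formation, and acidification frees the hydroxy acid.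

Step 2
Reactants: 3 15-hydroxypentadecanoic acid
Product: 4 tert-butyl 15-hydroxypentadecanoate
Conditions: tert-butyl 2,2,2-trichloroacetimidate (2 equiv), THF/cyclohexane 1:1, rt to 40 °C, no added catalyst
Reagents that add atoms: tert-butyl 2,2,2-trichloroacetimidate, CC(C)(C)OC(=N)C(Cl)(Cl)Cl
Why: Imidate esterification is chemoselective because the carboxylic acid protonates the imidate and captures the tert-butyl cation, whereas the primary alcohol does not react without a Lewis acid.

Step 3
Reactants: 4 tert-butyl 15-hydroxypentadecanoate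
Product: 6 tert-butyl 15-(benzyloxy)pentadecanoate, via sodium alkoxide 5 (not isolated)
Conditions: NaH (1.3 equiv), BnBr (1.3 equiv), n-Bu4NI (cat.), THF/DMF 4:1, 0 °C to rt
Reagents that add atoms: benzyl bromide, BrCc1ccccc1
Why: Williamson ether synthesis; the hindered tert-butyl ester resists transesterification by the primary alkoxide.

Step 4
Reactants: 7 monomethyl sebacate (10-methoxy-10-oxodecanoic acid)
Product: 8 methyl 10-chloro-10-oxodecanoate
Conditions: (COCl)2 (1.5 equiv), DMF (cat.), CH2Cl2, 0 °C to rt; concentrate, strip with toluene, use crude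
Reagents that add atoms: oxalyl chloride, ClC(=O)C(=O)Cl
Why: DMF-catalysed (Vilsmeier-type) acid chloride formation leaves the methyl ester untouched.

Step 5
Reactants: 6 tert-butyl 15-(benzyloxy)pentadecanoate (2.1 equiv); 8 methyl 10-chloro-10-oxodecanoate (1.0 equiv)
Product: 11 1-tert-butyl 12-methyl 2-[13-(benzyloxy)tridecyl]-3-oxododecanedioate (racemic), via lithium ester enolate 9 (not isolated), via lithium keto ester enolate 10 (not isolated)
Conditions: LiN(i-Pr)2 (2.1 equiv), THF, −78 °C, 45 min; then 8 in THF dropwise, −78 °C, 1 h; sat. aq. NH4Cl; the excess 6 is recovered on chromatography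
Reagents that add atoms: none
Why: Crossed Claisen condensation in which the preformed, non-self-condensing tert-butyl ester enolate is C-acylated by the acid chloride (far more electrophilic than the methyl ester) and the second equivalent of enolate stores the product as its stabilised enolate until the quench; the new stereocentre is racemic and is removed in step 6.

Step 6
Reactants: 11 1-tert-butyl 12-methyl 2-[13-(benzyloxy)tridecyl]-3-oxododecanedioate
Product: 13 methyl 24-(benzyloxy)-10-oxotetracosanoate, via β-keto acid 12 (not isolated)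
Conditions: CF3CO2H/CH2Cl2 1:4, rt, 3 h; concentrate; toluene, 90 °C, 1 h
Reagents that add atoms: none
Why: Acidolysis of the tert-butyl ester (loss of isobutene) followed by thermal decarboxylation of the β-keto acid through a six-membered transition state gives the ketone without retro-Claisen cleavage, while the benzyl ether and methyl ester are stable to the acid.

Step 7
Reactants: 13 methyl 24-(benzyloxy)-10-oxotetracosanoate
Product: 15 24-(benzyloxy)-10-oxotetracosanoic acid, via lithium 24-(benzyloxy)-10-oxotetracosanoate 14 (not isolated)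
Conditions: LiOH·H2O (3 equiv), THF/MeOH/H2O 3:1:1, 40 °C; then 1 M HCl
Reagents that add atoms: lithium hydroxide, [Li+].[OH-]
Why: Saponification of the unhindered methyl ester removes the only group that hydrazine could convert into an acyl hydrazide in the next step.

Step 8
Reactants: 15 24-(benzyloxy)-10-oxotetracosanoic acid
Product: 18 24-(benzyloxy)tetracosanoic acid, via potassium hydrazone carboxylate 16 (not isolated), via potassium 24-(benzyloxy)tetracosanoate 17 (not isolated)
Conditions: N2H4·H2O (5 equiv), KOH (5 equiv), diethylene glycol, 130 °C, 2 h; then distil to 200 °C, 4 h; then aq. HCl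
Reagents that add atoms: none
Why: Wolff–Kishner reduction (Huang-Minlon modification) turns the ketone into a methylene by base-induced loss of N2 from the hydrazone, and long-chain keto carboxylates and benzyl ethers tolerate the hot base.

Step 9
Reactants: 18 24-(benzyloxy)tetracosanoic acid
Product: 19 24-hydroxytetracosanoic acid
Conditions: H2 (1 atm), 10% Pd/C, THF/EtOH 1:1, 40 °C
Reagents that add atoms: none
Why: Catalytic hydrogenolysis cleaves the benzylic C–O bond cleanly and nothing else in the molecule is reducible.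

Step 10
Reactants: 19 24-hydroxytetracosanoic acid
Product: 21 24-tetracosanolide, via mixed anhydride 20 (not isolated)
Conditions: 2,4,6-Cl3C6H2COCl (1.5 equiv), Et3N (2 equiv), THF, 40 °C, 2 h; then syringe-pump addition over 10 h to DMAP (6 equiv), toluene, reflux (final about 1 mM)
Reagents that add atoms: none
Why: Yamaguchi macrolactonisation; DMAP-mediated acyl transfer from the mixed anhydride at high dilution favours the strain-free 25-membered ring over oligomers.

## Compound list

1 | ω-pentadecalactone (oxacyclohexadecan-2-one) | O=C1CCCCCCCCCCCCCCO1 | starting material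
2 | potassium 15-hydroxypentadecanoate | [K+].[O-]C(=O)CCCCCCCCCCCCCCO | intermediate
3 | 15-hydroxypentadecanoic acid | OC(=O)CCCCCCCCCCCCCCO | intermediate
4 | tert-butyl 15-hydroxypentadecanoate | CC(C)(C)OC(=O)CCCCCCCCCCCCCCO | intermediate
5 | sodium 15-tert-butoxy-15-oxopentadecan-1-olate | CC(C)(C)OC(=O)CCCCCCCCCCCCCC[O-].[Na+] | intermediate
6 | tert-butyl 15-(benzyloxy)pentadecanoate | CC(C)(C)OC(=O)CCCCCCCCCCCCCCOCc1ccccc1 | intermediate
7 | monomethyl sebacate (10-methoxy-10-oxodecanoic acid) | COC(=O)CCCCCCCCC(=O)O | starting material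
8 | methyl 10-chloro-10-oxodecanoate | COC(=O)CCCCCCCCC(=O)Cl | intermediate
9 | lithium enolate of tert-butyl 15-(benzyloxy)pentadecanoate | [Li+].[O-]C(OC(C)(C)C)=CCCCCCCCCCCCCCOCc1ccccc1 | intermediate
10 | lithium enolate of the β-keto diester 11 | [Li+].[O-]C(CCCCCCCCC(=O)OC)=C(CCCCCCCCCCCCCOCc1ccccc1)C(=O)OC(C)(C)C | intermediate
11 | 1-tert-butyl 12-methyl 2-[13-(benzyloxy)tridecyl]-3-oxododecanedioate (racemic) | CC(C)(C)OC(=O)C(CCCCCCCCCCCCCOCc1ccccc1)C(=O)CCCCCCCCC(=O)OC | intermediate
12 | 2-[13-(benzyloxy)tridecyl]-12-methoxy-3,12-dioxododecanoic acid | OC(=O)C(CCCCCCCCCCCCCOCc1ccccc1)C(=O)CCCCCCCCC(=O)OC | intermediate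
13 | methyl 24-(benzyloxy)-10-oxotetracosanoate | COC(=O)CCCCCCCCC(=O)CCCCCCCCCCCCCCOCc1ccccc1 | intermediate
14 | lithium 24-(benzyloxy)-10-oxotetracosanoate | [Li+].[O-]C(=O)CCCCCCCCC(=O)CCCCCCCCCCCCCCOCc1ccccc1 | intermediate
15 | 24-(benzyloxy)-10-oxotetracosanoic acid | OC(=O)CCCCCCCCC(=O)CCCCCCCCCCCCCCOCc1ccccc1 | intermediate
16 | potassium 24-(benzyloxy)-10-hydrazinylidenetetracosanoate | [K+].[O-]C(=O)CCCCCCCCC(=NN)CCCCCCCCCCCCCCOCc1ccccc1 | intermediate
17 | potassium 24-(benzyloxy)tetracosanoate | [K+].[O-]C(=O)CCCCCCCCCCCCCCCCCCCCCCCOCc1ccccc1 | intermediate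
18 | 24-(benzyloxy)tetracosanoic acid | OC(=O)CCCCCCCCCCCCCCCCCCCCCCCOCc1ccccc1 | intermediate
19 | 24-hydroxytetracosanoic acid | OC(=O)CCCCCCCCCCCCCCCCCCCCCCCO | intermediate
20 | 24-hydroxytetracosanoic 2,4,6-trichlorobenzoic anhydride | Clc1cc(Cl)c(C(=O)OC(=O)CCCCCCCCCCCCCCCCCCCCCCCO)c(Cl)c1 | intermediate
21 | 24-tetracosanolide (oxacyclopentacosan-2-one) | O=C1CCCCCCCCCCCCCCCCCCCCCCCO1 | target

## Summary

Total step count: 10. Longest linear sequence: 9 steps (steps 1–3 and 5–10); step 4 is a one-step side branch.

Three steps most likely to fail: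

**Step 5 (crossed Claisen; risks are O-acylation, ketene formation from 8, and the need for excess enolate).** The fallback sets out from 8 and 6 and comes back at 11. Acid chloride 8 is reduced under Rosenmund conditions (H2, Pd/BaSO4, 2,6-lutidine, THF) to methyl 10-oxodecanoate F1. Enolate 9, made from 6 with 1.05 equiv LiN(i-Pr)2 in THF at −78 °C, adds to F1 in an aldol addition with 1:1 stoichiometry to give the lithium aldolate F2. Aqueous NH4Cl protonates it to 1-tert-butyl 12-methyl 2-[13-(benzyloxy)tridecyl]-3-hydroxydodecanedioate F3 (diastereomer mixture, of no consequence). Dess–Martin periodinane with NaHCO3 in CH2Cl2 then oxidises F3 to β-keto diester 11.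

**Step 8 (Wolff–Kishner at 200 °C; risks are incomplete reduction, azine formation and poor solubility).** The fallback sets out from 13 and comes back at 18, bypassing steps 7 and 8. NaBH4 in THF/MeOH at 0 °C reduces the ketone to methyl 24-(benzyloxy)-10-hydroxytetracosanoate F4. 1,1'-Thiocarbonyldiimidazole with catalytic DMAP in 1,2-dichloroethane at 70 °C gives O-[24-(benzyloxy)-1-methoxy-1-oxotetracosan-10-yl] 1H-imidazole-1-carbothioate F5. Barton–McCombie deoxygenation (n-Bu3SnH, AIBN, toluene, reflux) gives methyl 24-(benzyloxy)tetracosanoate F6. LiOH in THF/MeOH/H2O gives lithium 24-(benzyloxy)tetracosanoate F7, and HCl then gives 18.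

**Step 10 (macrolactonisation; risk is oligomerisation).** The fallback sets out from 19 and comes back at 21, closing the ring by O-alkylation instead of O-acylation. Refluxing 48% aq. HBr/AcOH converts 19 into 24-bromotetracosanoic acid F8. Slow addition of F8 to Cs2CO3 in DMF at 80 °C (final about 2 mM) forms cesium 24-bromotetracosanoate F9, which cyclises by intramolecular SN2 displacement of bromide to 21.

## Further compounds

F1 | step 5 | methyl 10-oxodecanoate | COC(=O)CCCCCCCCC=O
F2 | step 5 | lithium aldolate of F3 | [Li+].[O-]C(CCCCCCCCC(=O)OC)C(CCCCCCCCCCCCCOCc1ccccc1)C(=O)OC(C)(C)C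
F3 | step 5 | 1-tert-butyl 12-methyl 2-[13-(benzyloxy)tridecyl]-3-hydroxydodecanedioate | OC(CCCCCCCCC(=O)OC)C(CCCCCCCCCCCCCOCc1ccccc1)C(=O)OC(C)(C)C
F4 | step 8 | methyl 24-(benzyloxy)-10-hydroxytetracosanoate | COC(=O)CCCCCCCCC(O)CCCCCCCCCCCCCCOCc1ccccc1
F5 | step 8 | O-[24-(benzyloxy)-1-methoxy-1-oxotetracosan-10-yl] 1H-imidazole-1-carbothioate | COC(=O)CCCCCCCCC(OC(=S)n1ccnc1)CCCCCCCCCCCCCCOCc1ccccc1
F6 | step 8 | methyl 24-(benzyloxy)tetracosanoate | COC(=O)CCCCCCCCCCCCCCCCCCCCCCCOCc1ccccc1
F7 | step 8 | lithium 24-(benzyloxy)tetracosanoate | [Li+].[O-]C(=O)CCCCCCCCCCCCCCCCCCCCCCCOCc1ccccc1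
F8 | step 10 | 24-bromotetracosanoic acid | OC(=O)CCCCCCCCCCCCCCCCCCCCCCCBr
F9 | step 10 | cesium 24-bromotetracosanoate | [Cs+].[O-]C(=O)CCCCCCCCCCCCCCCCCCCCCCCBr
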